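## Structural features

The target is a 3,4-dihydro-2H-pyran (ring A: O1, C2 to C6) joined through a C4 acetic ester to the primary oxygen of hydroxytyrosol, whose catechol (ring B) is free. Ring A carries a methyl group at C2, a formyl group at C3, the CH2CO2R arm at C4 and a methyl ester at C5, so that O1–C6=C5–CO2Me is a vinylogous carbonate. C2, C3 and C4 are contiguous stereocentres, all S, with methyl and formyl cis and formyl and acetate arm trans. The formyl group is α to the C3 hydrogen and β to O1, so base can epimerise C3 or open ring A by retro-oxa-Michael cleavage and thereby scramble C2; the catechol is easily oxidised and is a nucleophile towards oxocarbenium ions. The two carboxyl groups bear different esters, and once the aldehyde is present they can no longer be told apart safely. The real difficulty is therefore to set three adjacent stereocentres on a ring that tolerates neither base nor strong acid, and to have the right ester on each carboxyl group before the aldehyde appears. The key step uses the unit O=CH–C3–C4–C5=C6(–O1): a γ,δ-unsaturated aldehyde whose δ-carbon carries the ring oxygen, which is the retron of a Claisen shift inside a cyclic enol acetal.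

## Logic of the disconnections

**14 to 13.** No skeletal bond is cut; the two phenolic O–H bonds are traced back to O–Si bonds. Ring B has to be masked while oxocarbenium ions, a silyl triflate and heat are in use. The gain is that the last step does not have to distinguish two esters next to a β-alkoxy aldehyde, as a late ester exchange would. The demand is a desilylation that neither enolises C3 nor opens ring A.

**13 to 12.** The C3–C4 bond of ring A is cut and the formyl oxygen is reconnected to C6 (Claisen transform). Ring A, the aldehyde and two stereocentres vanish; 12 keeps only the carbinol centre and a labile acetal centre. Two points of the precursor are changed: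
- The CH2 arm already carries the silylated aryl-ethyl ester, so no ester exchange follows the key step.
- The descriptor of the reactive epimer is put right. With the S carbinol, alkenyl trans to methyl is (2S,4S), because the ring oxygen bound to the methyl-bearing carbon outranks the vinyl-bound one. The label (2R,4S) would denote the cis epimer.

The forward step needs a boat transition state, the trans acetal epimer, the E alkene, and a shift that is faster than cycloreversion of the dioxin.

**12 to 11.** The C5=C6 π bond of the dioxin is traced back to C5–H and C6–OMe. The enol acetal is too labile to be assembled directly, whereas its saturated 6-methoxy form is an ordinary bis-acetal. The demand is ionisation at C6 only, not at C2, under conditions that leave the doubly activated CH2 group and the alkene geometry alone.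

**11 to 7 and 9.** The cuts are C2–O1, C2–O3 and O1–C6. This joins an achiral alkenyl acetal to a four-carbon chiral unit. O1 bridges two acetal carbons and must therefore come from a carbonyl oxygen; two dimethyl acetals cannot supply it. So 9 has to enter at the aldehyde level, as 10, which is not isolated. The demand is an acid strong enough to ionise the ester-deactivated acetal of 7 yet too mild to eliminate an alkoxy group towards the conjugated dienyl ether or to dehydrate 10.

**9 to 8.** The carbinol C–H bond is cut. An enantioselective ketone reduction is the only source of absolute configuration; it must give the S alcohol without touching the acetal.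

**7 to 6.** The two O–Si bonds are cut; the forward step is a routine silylation that must not move the alkene.

**6 to 4 and 5.** The ester C–O bond of the unconjugated carboxyl group is cut. In 4 the two esters differ sharply (conjugated and α-branched against unhindered), and no stereocentre or aldehyde is present yet, so this is the safest point to differentiate them. The demand is site selectivity between the two esters and between the primary alcohol and the phenols of 5, which points to an enzyme.

**4 to 1 and 2.** The C–C bond between the acetal carbon and the α-carbon is cut. Since 1 is a symmetrical vinylogous malonate, both nucleophilic termini lead to the same product, 3, and regiochemistry is no issue. The demand is to stop at the acetal oxidation level and to reach the E trisubstituted alkene under thermodynamic control.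

## Other disconnections considered

**Alternative 1:** The cut goes through C2–C3 and O1–C6. It takes C2 and O1 out of ring A as acetaldehyde A2 and leaves the 1-methoxy diene ester A1, methyl (2Z,3E)-5-[(tert-butyldimethylsilyl)oxy]-2-(methoxymethylidene)pent-3-enoate. Forward, a chiral Lewis acid would activate A2 for an endo hetero-Diels–Alder addition to A1 and close the 3,6-dihydro-2H-pyran A3 with C2, C3 and C6 all cis. By the sequence rules this all-cis compound is (2S,3R,6S), not (2S,3S,6S): C3 is R because CH2OSi ranks below C2, although the arrangement in space is that of the target.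
- In its favour: two bonds, the ring and two stereocentres would come from simple achiral partners in one catalytic step. The cis C2/C3 relationship follows from the endo rule, and no intermediate is as labile as an enol acetal.
- Against it here: A1 is a push–pull diene, so it is a poor partner for an unactivated, volatile, enolisable aldehyde, and enantiocontrol with so small a dienophile is the least secure point. After the cycloaddition C4 is still sp2. The acetate arm must then be added anti to the C3 substituent with loss of the C6 methoxy group, the C3 carbinol deprotected and oxidised, and the aryl-ethyl ester installed. That is at least four more steps, with one more stereocentre to control.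
- Comparison: both plans close ring A in the key step, but the chosen plan forms C3 and C4 together and delivers C3 at the aldehyde level. On robustness of the ring-forming intermediate Alternative 1 is the better plan. On the source of chirality the two are equal (a catalyst in both). On step economy Alternative 1 is behind.

**Alternative 2:** The cut goes through C4–C5, C2=C3 and O1–C2 and gives three components: the enal A4 (the bis-silylated aryl-ethyl ester of (3E)-5-oxopent-3-enoic acid), methyl formylacetate A5 and acetaldehyde A2. Forward, a chiral secondary-amine catalyst would direct the Michael addition of A5 to the iminium ion of A4 (C4–C5). The freed aldehyde would condense with A2 (C2=C3), and the enol oxygen of the formyl ester would close ring A by oxa-Michael addition (O1–C2) to give A6, which is the same compound as 13.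
- In its favour: the greatest convergence, the final ester in place from the start, no change of oxidation state, and a ring closure that mirrors the ring–chain behaviour of the natural aglycone.
- Against it here: only C4 is set by the catalyst. C2 and C3 arise from a reversible oxa-Michael addition and a protonation, so the C2 epimer is expected alongside. The condensation must pick one aldehyde α-position in the presence of a formyl ester and of self-condensing A2. A4 has an acidic γ-methylene group and A5 does not keep.
- Comparison: on step economy Alternative 2 is clearly the better plan (one operation against seven steps to 13). On control of C4 it is equal. On control of C2 relative to C3 and C4 the chosen plan is stronger, because a concerted shift relays one fixed carbinol centre to both new centres, whereas the cascade leaves C2 to an equilibrium.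

**Alternative 3:** The cut goes through O1–C6 and C4–C5. It removes C5 and C6 as methyl propiolate A8 and leaves the acyclic hydroxy enoate A7, the bis-silylated aryl-ethyl (2E,4R,5S)-4-(silyloxymethyl)-5-hydroxyhex-2-enoate, in which C2 and C3 of ring A are already set. Forward, a nucleophilic amine or phosphine catalyst would add the alkoxide of A7 to A8 (O1–C6), and the vinyl anion equivalent at C5 would add to the enoate β-carbon (C4–C5) to give A9. By the sequence rules A9 is (2S,3R,4S), not (2S,3S,4S), for the same reason as A3.
- In its favour: alkoxide addition to propiolates is dependable, the final ester is in place, the vinylogous carbonate forms directly, and C2 and C3 are fixed by acyclic stereocontrol before the ring exists.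
- Against it here: the carbon–carbon bond-forming stage competes with simple protonation to an open β-alkoxyacrylate. Facial selectivity at C4 rests on 1,2-induction from C3 alone. C3 is at the alcohol level, so selective removal of the alkyl silyl ether, oxidation and final desilylation follow. A7 needs an asymmetric synthesis of several steps of its own.
- Comparison: on predictability of the individual reaction types Alternative 3 is the equal or the better of the chosen plan, since it has no enol acetal and no equilibrating acetal centre. On structure the chosen plan creates C3 and C4 in one event at the right oxidation level. On step economy the chosen plan is shorter overall.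

Key step: step 7

Assumption: the acetal carbon of 11 and 12 is taken to be configurationally labile under weak acid, so both are carried as epimer mixtures and 12 is drawn as its reactive (2S,4S) form.

## Route

Step 1
Reactants: 1 dimethyl (2E)-pent-2-enedioate (dimethyl glutaconate); 2 trimethyl orthoformate
Product: 4 dimethyl (2E)-2-(dimethoxymethyl)pent-2-enedioate, via dimethyl (3E)-2-(dimethoxymethyl)pent-3-enedioate 3 (not isolated)
Conditions: TMSOTf (1.5 equiv), iPr2NEt (1.3 equiv), CH2Cl2, 0 → −78 °C; aq NaHCO3; then Et3N (0.2 equiv), MeCN, rt
Reagents that add atoms: none
Why: Soft enolisation gives the silyl dienolate of 1, which adds to the dimethoxycarbenium ion from 2 in a Mukaiyama-type orthoformate alkylation; both nucleophilic termini are equivalent, so only 3 can form. Amine-catalysed prototropic shift then moves the alkene into conjugation with the branched ester, and the E isomer (CH2 arm trans to CO2Me, as in tiglates) should be the thermodynamic trisubstituted enoate; 4 has no stereocentre.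

Step 2
Reactants: 4 dimethyl (2E)-2-(dimethoxymethyl)pent-2-enedioate; 5 hydroxytyrosol
Product: 6 5-[2-(3,4-dihydroxyphenyl)ethyl] 1-methyl (2E)-2-(dimethoxymethyl)pent-2-enedioate
Conditions: Novozym 435 (immobilised Candida antarctica lipase B), 2-methylbutan-2-ol, 5 Å MS, 45 °C, Ar
Reagents that add atoms: none
Why: Lipase-catalysed transesterification: the enzyme accepts the unhindered CH2CO2Me group but not the conjugated, α-branched ester, and it acylates the primary alcohol of 5 in preference to the phenols. The neutral medium leaves the acetal and the alkene geometry untouched.

Step 3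
Reactants: 6 5-[2-(3,4-dihydroxyphenyl)ethyl] 1-methyl (2E)-2-(dimethoxymethyl)pent-2-enedioate
Product: 7 5-(2-{3,4-bis[(tert-butyldimethylsilyl)oxy]phenyl}ethyl) 1-methyl (2E)-2-(dimethoxymethyl)pent-2-enedioate
Conditions: TBSCl (2.3 equiv), imidazole, DMF, 0 °C → rt
Reagents that add atoms: tert-butyldimethylsilyl chloride, CC(C)(C)[Si](C)(C)Cl
Why: Standard silylation of both phenols; imidazole is too weak a base to move the alkene. The bulky silyl ethers shield ring B from the oxocarbenium ions of steps 5 and 6 and can be removed at the end without base.

Step 4
Reactants: 8 4,4-dimethoxybutan-2-one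
Product: 9 (2S)-4,4-dimethoxybutan-2-ol
Conditions: S-selective alcohol dehydrogenase (ADH-A from Rhodococcus ruber), NADH (cat.), iPrOH, phosphate buffer pH 7.5, 30 °C
Reagents that add atoms: none
Why: Biocatalytic ketone reduction: the enzyme delivers hydride to the Re face of the methyl ketone, which gives the S carbinol, the only source of absolute configuration in the route. The acetal is stable at neutral pH.

Step 5
Reactants: 9 (2S)-4,4-dimethoxybutan-2-ol; 7 5-(2-{3,4-bis[(tert-butyldimethylsilyl)oxy]phenyl}ethyl) 1-methyl (2E)-2-(dimethoxymethyl)pent-2-enedioate
Product: 11 5-(2-{3,4-bis[(tert-butyldimethylsilyl)oxy]phenyl}ethyl) 1-methyl (2E)-2-[(4S)-6-methoxy-4-methyl-1,3-dioxan-2-yl]pent-2-enedioate (epimer mixture at C2 and C6 of the dioxane), via (3S)-3-hydroxybutanal 10 (not isolated)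
Conditions: 9, H2O (1.1 equiv), Amberlyst-15, MeCN, rt; filter; then 7, CSA (5 mol %), CH2Cl2, 0 °C → rt, closed flask
Reagents that add atoms: water, O
Why: Acid-catalysed transacetalisation of the aldoxane type: 10 takes the place of a 1,3-diol, its hydroxyl and its carbonyl oxygen (as the methyl hemiacetal) becoming O3 and O1 of the 1,3-dioxane, while one methoxy group stays on C6. The diequatorial 2,4-cis acetal is expected to dominate; C2 and C6 need no control because C6 becomes sp2 in step 6 and C2 is equilibrated in step 7, and the carbinol C–O bond is never broken.

Step 6
Reactants: 11 5-(2-{3,4-bis[(tert-butyldimethylsilyl)oxy]phenyl}ethyl) 1-methyl (2E)-2-[(4S)-6-methoxy-4-methyl-1,3-dioxan-2-yl]pent-2-enedioate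
Product: 12 5-(2-{3,4-bis[(tert-butyldimethylsilyl)oxy]phenyl}ethyl) 1-methyl (2E)-2-[(2S,4S)-4-methyl-4H-1,3-dioxin-2-yl]pent-2-enedioate (alkenyl trans to methyl; formed in admixture with its (2R,4S) cis epimer)
Conditions: TMSOTf (1.2 equiv), iPr2NEt (1.5 equiv), CH2Cl2, −40 → 0 °C; aq NaHCO3
Reagents that add atoms: none
Why: Silyl triflate–amine conversion of an acetal into an enol ether: the triflate ionises the exocyclic methoxy group at C6 (the acetal at C2 is deactivated by the acrylate ester), and the hindered amine removes a C5 proton from the cyclic oxocarbenium ion. Low temperature and a near-stoichiometric charge limit silylation of the doubly activated CH2 group; C4 is untouched.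

Step 7
Reactants: 12 5-(2-{3,4-bis[(tert-butyldimethylsilyl)oxy]phenyl}ethyl) 1-methyl (2E)-2-[(2S,4S)-4-methyl-4H-1,3-dioxin-2-yl]pent-2-enedioate (with its cis epimer)
Product: 13 methyl (2S,3S,4S)-4-[2-(2-{3,4-bis[(tert-butyldimethylsilyl)oxy]phenyl}ethoxy)-2-oxoethyl]-3-formyl-2-methyl-3,4-dihydro-2H-pyran-5-carboxylate
Conditions: PivOH (5 mol %), toluene (0.02 M), 110 °C, sealed tube, Ar
Reagents that add atoms: none
Why: This is a Claisen rearrangement of an allyl vinyl ether whose halves are joined through the acetal carbon: the enol ether C5=C6–O1 of the dioxin and the unit C2–Cα=Cβ reorganise so that C5–Cβ forms while O1–C2 breaks, which frees the formyl group and leaves the new enol ether O–CH=C(CO2Me). The closest known reaction type is the Claisen ring contraction of 2-alkenyl-4H-1,3-dioxins to 3,4-dihydro-2H-pyran-3-carbaldehydes, with the dioxanone-to-dihydropyran Ireland–Claisen rearrangement as its ester-enolate relative. Ring A is closed by the sigmatropic bond formation itself, not by an ionic cyclisation: the new σ-bond joins two carbons already tied together through C4–O3–C2, so the transition state is bicyclo[2.2.2]octane-like and must be a boat. C2 of ring A is the untouched carbinol carbon. C3 is set by the face of the enol ether that the pseudoaxial alkenyl group covers, and with alkenyl trans to methyl this face puts the formyl group cis to the methyl group. C4 is set by the alkene geometry: in the E isomer the CH2CO2R arm lies on the acetal-carbon side, points towards the O3–C4 bridge of the boat and ends up trans to the formyl group. The step needs the trans acetal epimer, the E alkene and a shift faster than retro-hetero-Diels–Alder cleavage. Pivalic acid equilibrates C2 so that the less crowded boat of the trans epimer (methyl turned away from the CH2CO2R arm) drains the mixture; the E geometry is the thermodynamic one from step 1; and the pairing of an electron-rich enol ether with an electron-poor acrylate, together with the gain of a C=O bond and a vinylogous carbonate, favours the shift.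

Step 8
Reactants: 13 methyl (2S,3S,4S)-4-[2-(2-{3,4-bis[(tert-butyldimethylsilyl)oxy]phenyl}ethoxy)-2-oxoethyl]-3-formyl-2-methyl-3,4-dihydro-2H-pyran-5-carboxylate
Product: 14 methyl (2S,3S,4S)-4-{2-[2-(3,4-dihydroxyphenyl)ethoxy]-2-oxoethyl}-3-formyl-2-methyl-3,4-dihydro-2H-pyran-5-carboxylate (target, CNP0172886.2)
Conditions: TBAF, AcOH (1:1, 2.4 equiv each), THF, 0 °C
Reagents that add atoms: none
Why: Fluoride cleavage of aryl silyl ethers, which is fast even when buffered with acetic acid. The buffer keeps the phenoxides protonated and avoids enolisation at C3 and retro-oxa-Michael opening of ring A; no stereocentre is touched.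

## Compound list

1 | dimethyl (2E)-pent-2-enedioate (dimethyl glutaconate) | COC(=O)/C=C/CC(=O)OC | starting material
2 | trimethyl orthoformate | COC(OC)OC | starting material
3 | dimethyl (3E)-2-(dimethoxymethyl)pent-3-enedioate (racemic) | COC(=O)C(C(OC)OC)/C=C/C(=O)OC | intermediate (not isolated)
4 | dimethyl (2E)-2-(dimethoxymethyl)pent-2-enedioate | COC(OC)/C(C(=O)OC)=C\CC(=O)OC | intermediate
5 | hydroxytyrosol, 4-(2-hydroxyethyl)benzene-1,2-diol | OCCc1ccc(O)c(O)c1 | starting material
6 | 5-[2-(3,4-dihydroxyphenyl)ethyl] 1-methyl (2E)-2-(dimethoxymethyl)pent-2-enedioate | COC(OC)/C(C(=O)OC)=C\CC(=O)OCCc1ccc(O)c(O)c1 | intermediate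
7 | 5-(2-{3,4-bis[(tert-butyldimethylsilyl)oxy]phenyl}ethyl) 1-methyl (2E)-2-(dimethoxymethyl)pent-2-enedioate | COC(OC)/C(C(=O)OC)=C\CC(=O)OCCc1ccc(O[Si](C)(C)C(C)(C)C)c(O[Si](C)(C)C(C)(C)C)c1 | intermediate
8 | 4,4-dimethoxybutan-2-one | CC(=O)CC(OC)OC | starting material
9 | (2S)-4,4-dimethoxybutan-2-ol | C[C@H](O)CC(OC)OC | intermediate
10 | (3S)-3-hydroxybutanal | C[C@H](O)CC=O | intermediate (not isolated)
11 | 5-(2-{3,4-bis[(tert-butyldimethylsilyl)oxy]phenyl}ethyl) 1-methyl (2E)-2-[(4S)-6-methoxy-4-methyl-1,3-dioxan-2-yl]pent-2-enedioate (C2 and C6 epimer mixture, chiefly 2,4-cis) | COC1C[C@H](C)OC(O1)/C(C(=O)OC)=C\CC(=O)OCCc1ccc(O[Si](C)(C)C(C)(C)C)c(O[Si](C)(C)C(C)(C)C)c1 | intermediate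
12 | 5-(2-{3,4-bis[(tert-butyldimethylsilyl)oxy]phenyl}ethyl) 1-methyl (2E)-2-[(2S,4S)-4-methyl-4H-1,3-dioxin-2-yl]pent-2-enedioate (alkenyl trans to methyl) | C[C@H]1C=CO[C@@H](O1)/C(C(=O)OC)=C\CC(=O)OCCc1ccc(O[Si](C)(C)C(C)(C)C)c(O[Si](C)(C)C(C)(C)C)c1 | intermediate (precursor of the key step)
13 | methyl (2S,3S,4S)-4-[2-(2-{3,4-bis[(tert-butyldimethylsilyl)oxy]phenyl}ethoxy)-2-oxoethyl]-3-formyl-2-methyl-3,4-dihydro-2H-pyran-5-carboxylate | COC(=O)C1=CO[C@@H](C)[C@@H](C=O)[C@@H]1CC(=O)OCCc1ccc(O[Si](C)(C)C(C)(C)C)c(O[Si](C)(C)C(C)(C)C)c1 | intermediate (product of the key step)
14 | methyl (2S,3S,4S)-4-{2-[2-(3,4-dihydroxyphenyl)ethoxy]-2-oxoethyl}-3-formyl-2-methyl-3,4-dihydro-2H-pyran-5-carboxylate | COC(=O)C1=CO[C@@H](C)[C@@H](C=O)[C@@H]1CC(=O)OCCc1ccc(O)c(O)c1 | target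

## Step count and least certain steps

Total step count: 8. Longest linear sequence: 7 steps (steps 1, 2, 3, 5, 6, 7, 8); step 4 lies on the short branch.

**Step 7 (key step).** Two things may go wrong.
- Cycloreversion of the dioxin (retro-hetero-Diels–Alder), or acid-induced ionisation at the acetal carbon followed by loss of the neighbouring methylene proton, may outpace the [3,3] shift. The enol acetal is a high-energy species with a low-energy ring-opened isomer.
- If epimerisation at the acetal carbon is slower than rearrangement, the cis epimer reacts through its own, more crowded boat and selectivity at C3 and C4 falls.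

Fallback: leave the pericyclic manifold for a stepwise ionic ring contraction of the Petasis–Ferrier type. Compound 12 (epimer mixture) would be treated with Me2AlCl in CH2Cl2 at −78 °C, which should ionise the O1–C2 bond to an aluminium enolate tethered to an alkenyl oxocarbenium ion. Recombination at the alkene terminus (six-membered; closure at the acetal carbon would give a four-membered ring) should give 13. Both acetal epimers pass through the same ion pair, so no epimerisation is needed. Facial selectivity would then rest on a chair-like closure with the methyl group equatorial, and C3 can settle trans to the C4 arm. This sets out from 12 and returns at 13 with no new isolated compound.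

**Step 5.** The acid needed to ionise the deactivated acetal may instead promote loss of methanol from it towards the conjugated dienyl ether, or dehydration and oligomerisation of the hydroxy aldehyde, and the equilibria may stop short of full conversion.

Fallback: an aprotic silyl-transfer acetalisation with a preformed chiral-pool aldehyde. Ethyl (3S)-3-hydroxybutanoate F1 would be silylated (TESCl, imidazole, CH2Cl2) to ethyl (3S)-3-[(triethylsilyl)oxy]butanoate F2 and reduced (iBu2AlH, CH2Cl2, −78 °C) to (3S)-3-[(triethylsilyl)oxy]butanal F3. F3 and 7 with TMSOTf (cat.) in CH2Cl2 at −78 °C should give 11: the silyl group leaves with one methoxy group of 7 and the other methoxy group ends on C6. This sets out from 7 and returns at 11.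

**Step 6.** Silylation or deprotonation at the doubly activated methylene group may cause alkene migration, loss of the E geometry or base-induced opening of the acetal; ionisation may also occur at C2 instead of C6.

Fallback: a base-free oxidative elimination. Compound 11 with PhSeH and BF3·OEt2 (cat.) in CH2Cl2 at −40 °C should give the 6-(phenylselanyl)-1,3-dioxane F4. Oxidation (H2O2, THF, 0 °C) should give the selenoxide F5, whose syn-elimination at room temperature can only remove a C5 proton and leads to 12. This sets out from 11 and returns at 12.

**Step 1.** Over-reaction may occur (loss of methanol from 3 or 4 under silyl triflate and amine, towards the dienyl ether), and the prototropic equilibrium may not settle cleanly on the E 2-ene.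

Fallback: make the dienyl ether on purpose and add methanol back. Compounds 1 and 2 in Ac2O at 130 °C should give dimethyl (2E)-4-(methoxymethylidene)pent-2-enedioate F6. NaOMe (cat.) in MeOH at 0 °C should add methoxide to the methoxymethylidene carbon, and protonation of the dienolate at the unsubstituted terminus (AcOH quench) should give 4. This sets out from 1 and 2 and returns at 4.

## Further compounds

F0 | step 7 | none | none
F1 | step 5 | ethyl (3S)-3-hydroxybutanoate | CCOC(=O)C[C@H](C)O
F2 | step 5 | ethyl (3S)-3-[(triethylsilyl)oxy]butanoate | CCOC(=O)C[C@H](C)O[Si](CC)(CC)CC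
F3 | step 5 | (3S)-3-[(triethylsilyl)oxy]butanal | O=CC[C@H](C)O[Si](CC)(CC)CC
F4 | step 6 | 5-(2-{3,4-bis[(tert-butyldimethylsilyl)oxy]phenyl}ethyl) 1-methyl (2E)-2-[(4S)-4-methyl-6-(phenylselanyl)-1,3-dioxan-2-yl]pent-2-enedioate | C[C@H]1CC([Se]c2ccccc2)OC(O1)/C(C(=O)OC)=C\CC(=O)OCCc1ccc(O[Si](C)(C)C(C)(C)C)c(O[Si](C)(C)C(C)(C)C)c1
F5 | step 6 | 5-(2-{3,4-bis[(tert-butyldimethylsilyl)oxy]phenyl}ethyl) 1-methyl (2E)-2-[(4S)-4-methyl-6-(phenylseleninyl)-1,3-dioxan-2-yl]pent-2-enedioate | C[C@H]1CC([Se](=O)c2ccccc2)OC(O1)/C(C(=O)OC)=C\CC(=O)OCCc1ccc(O[Si](C)(C)C(C)(C)C)c(O[Si](C)(C)C(C)(C)C)c1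
F6 | step 1 | dimethyl (2E)-4-(methoxymethylidene)pent-2-enedioate | COC=C(/C=C/C(=O)OC)C(=O)OC
A1 | alternative 1 | methyl (2Z,3E)-5-[(tert-butyldimethylsilyl)oxy]-2-(methoxymethylidene)pent-3-enoate | CO/C=C(/C=C/CO[Si](C)(C)C(C)(C)C)C(=O)OC
A2 | alternative 1 | acetaldehyde | CC=O
A3 | alternative 1 | methyl (2S,3R,6S)-3-{[(tert-butyldimethylsilyl)oxy]methyl}-6-methoxy-2-methyl-3,6-dihydro-2H-pyran-5-carboxylate | COC(=O)C1=C[C@H](CO[Si](C)(C)C(C)(C)C)[C@H](C)O[C@@H]1OC
A4 | alternative 2 | 2-{3,4-bis[(tert-butyldimethylsilyl)oxy]phenyl}ethyl (3E)-5-oxopent-3-enoate | O=C/C=C/CC(=O)OCCc1ccc(O[Si](C)(C)C(C)(C)C)c(O[Si](C)(C)C(C)(C)C)c1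
A5 | alternative 2 | methyl 3-oxopropanoate (methyl formylacetate) | COC(=O)CC=O
A6 | alternative 2 | methyl (2S,3S,4S)-4-[2-(2-{3,4-bis[(tert-butyldimethylsilyl)oxy]phenyl}ethoxy)-2-oxoethyl]-3-formyl-2-methyl-3,4-dihydro-2H-pyran-5-carboxylate | COC(=O)C1=CO[C@@H](C)[C@@H](C=O)[C@@H]1CC(=O)OCCc1ccc(O[Si](C)(C)C(C)(C)C)c(O[Si](C)(C)C(C)(C)C)c1
A7 | alternative 3 | 2-{3,4-bis[(tert-butyldimethylsilyl)oxy]phenyl}ethyl (2E,4R,5S)-4-{[(tert-butyldimethylsilyl)oxy]methyl}-5-hydroxyhex-2-enoate | O[C@@H](C)[C@@H](CO[Si](C)(C)C(C)(C)C)/C=C/C(=O)OCCc1ccc(O[Si](C)(C)C(C)(C)C)c(O[Si](C)(C)C(C)(C)C)c1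
A8 | alternative 3 | methyl propiolate | C#CC(=O)OC
A9 | alternative 3 | methyl (2S,3R,4S)-4-[2-(2-{3,4-bis[(tert-butyldimethylsilyl)oxy]phenyl}ethoxy)-2-oxoethyl]-3-{[(tert-butyldimethylsilyl)oxy]methyl}-2-methyl-3,4-dihydro-2H-pyran-5-carboxylate | COC(=O)C1=CO[C@@H](C)[C@@H](CO[Si](C)(C)C(C)(C)C)[C@@H]1CC(=O)OCCc1ccc(O[Si](C)(C)C(C)(C)C)c(O[Si](C)(C)C(C)(C)C)c1
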